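**Retrosynthetic overview**
1. Target 10 comes from its 5,7-di-O-benzyl ether 9 by hydrogenolysis.
2. Ring C of 9 is closed last (O1–C2 bond) by oxidative cyclisation of the 2'-hydroxychalcone 7.
3. The Cα–Cβ bond of 7 is the key C–C bond: a crossed (Claisen–Schmidt) aldol condensation of ring A acetophenone 4 with ring B aldehyde 5.
4. Acetophenone 4 comes from phloroacetophenone 1 by bis-O-benzylation (2), ring dibromination (3) and copper-catalysed double methoxylation.
5. Rings A and B are bought intact; ring C is the only ring formed.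

Assumption: the target has no stereocentre and no stereogenic double bond, so the SMILES given is the single compound to be made and no enantiocontrol is needed.
Assumption: in twofold reactions of one kind (steps 1, 2, 3 and 6) the half-reacted species are not numbered.

**Step 1**
Reactants: 1 2,4,6-trihydroxyacetophenone (dried from the commercial monohydrate)
Product: 2 4,6-bis(benzyloxy)-2-hydroxyacetophenone
Conditions: BnBr (2.1 equiv), K2CO3 (2.5 equiv), DMF, rt, 16 h
Reagents that add atoms: benzyl bromide, BrCc1ccccc1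
Why: Williamson ether synthesis in which the 4-OH and one ortho OH are benzylated while the last ortho OH stays locked in a hydrogen bond to the carbonyl and is left free.

**Step 2**
Reactants: 2 4,6-bis(benzyloxy)-2-hydroxyacetophenone
Product: 3 4,6-bis(benzyloxy)-3,5-dibromo-2-hydroxyacetophenone
Conditions: NBS (2.1 equiv), DMF, 0 °C to rt, dark, 2 h
Reagents that add atoms: N-bromosuccinimide, O=C1CCC(=O)N1Br
Why: Electrophilic aromatic bromination at the only two ring C–H positions, each ortho/para to three oxygen donors and far more reactive than the benzyl rings or the acetyl α-carbon.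

**Step 3**
Reactants: 3 4,6-bis(benzyloxy)-3,5-dibromo-2-hydroxyacetophenone
Product: 4 4,6-bis(benzyloxy)-2-hydroxy-3,5-dimethoxyacetophenone
Conditions: NaOMe (12 equiv, 28% in MeOH), CuBr (0.4 equiv), DMF, 110 °C, Ar, 6 h; then 1 M HCl
Reagents that add atoms: sodium methoxide, [Na+].[O-]C
Why: Ullmann-type copper-catalysed methanolysis of electron-rich aryl bromides (the 5-bromovanillin to syringaldehyde reaction type), which benzyl ethers and the phenoxide/ketone tolerate.

**Step 4**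
Reactants: 4 4,6-bis(benzyloxy)-2-hydroxy-3,5-dimethoxyacetophenone; 5 2,3-dimethoxybenzaldehyde (1.3 equiv)
Product: 7 (E)-1-[4,6-bis(benzyloxy)-2-hydroxy-3,5-dimethoxyphenyl]-3-(2,3-dimethoxyphenyl)prop-2-en-1-one, via aldol adduct 6 (not isolated)
Conditions: KOH (10 equiv, 50% aq.), EtOH, rt, 36 h; then 1 M HCl
Reagents that add atoms: none
Why: Claisen–Schmidt crossed aldol condensation between a non-enolisable aldehyde and a hindered ketone that cannot self-condense; E1cB dehydration of racemic adduct 6 removes its stereocentre and gives the thermodynamic E-enone.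

**Step 5**
Reactants: 7 (E)-1-[4,6-bis(benzyloxy)-2-hydroxy-3,5-dimethoxyphenyl]-3-(2,3-dimethoxyphenyl)prop-2-en-1-one
Product: 9 5,7-bis(benzyloxy)-2-(2,3-dimethoxyphenyl)-6,8-dimethoxy-4H-chromen-4-one, via flavanone 8 (not isolated)
Conditions: I2 (0.1 equiv), DMSO, 120 °C, 3 h; aq. Na2S2O3 work-up
Reagents that add atoms: none
Why: Iodine-catalysed oxidative cyclisation in which intramolecular oxa-Michael addition gives racemic flavanone 8, α-iodination and loss of HI give the flavone (erasing the C2 stereocentre), and DMSO reoxidises HI to I2.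

**Step 6**
Reactants: 9 5,7-bis(benzyloxy)-2-(2,3-dimethoxyphenyl)-6,8-dimethoxy-4H-chromen-4-one
Product: 10 5,7-dihydroxy-2-(2,3-dimethoxyphenyl)-6,8-dimethoxy-4H-chromen-4-one (5,7-dihydroxy-6,8,2',3'-tetramethoxyflavone)
Conditions: H2 (1 atm), 10% Pd/C, EtOAc–MeOH 1:1, rt, 3 h
Reagents that add atoms: none
Why: Catalytic hydrogenolysis cleaves both benzyl aryl ethers while the methyl ethers are inert and the chromone C2=C3 bond (a vinylogous ester) is reduced much more slowly.

**Compound list**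
1 | 2,4,6-trihydroxyacetophenone | CC(=O)c1c(O)cc(O)cc1O | starting material
2 | 4,6-bis(benzyloxy)-2-hydroxyacetophenone | CC(=O)c1c(O)cc(OCc2ccccc2)cc1OCc1ccccc1 | intermediate
3 | 4,6-bis(benzyloxy)-3,5-dibromo-2-hydroxyacetophenone | CC(=O)c1c(O)c(Br)c(OCc2ccccc2)c(Br)c1OCc1ccccc1 | intermediate
4 | 4,6-bis(benzyloxy)-2-hydroxy-3,5-dimethoxyacetophenone | CC(=O)c1c(O)c(OC)c(OCc2ccccc2)c(OC)c1OCc1ccccc1 | intermediate
5 | 2,3-dimethoxybenzaldehyde | COc1cccc(C=O)c1OC | starting material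
6 | racemic 1-[4,6-bis(benzyloxy)-2-hydroxy-3,5-dimethoxyphenyl]-3-(2,3-dimethoxyphenyl)-3-hydroxypropan-1-one (aldol adduct, not isolated) | COc1cccc(C(O)CC(=O)c2c(O)c(OC)c(OCc3ccccc3)c(OC)c2OCc2ccccc2)c1OC | intermediate
7 | (E)-1-[4,6-bis(benzyloxy)-2-hydroxy-3,5-dimethoxyphenyl]-3-(2,3-dimethoxyphenyl)prop-2-en-1-one | COc1cccc(/C=C/C(=O)c2c(O)c(OC)c(OCc3ccccc3)c(OC)c2OCc2ccccc2)c1OC | intermediate
8 | racemic 5,7-bis(benzyloxy)-2-(2,3-dimethoxyphenyl)-6,8-dimethoxychroman-4-one (flavanone, not isolated) | COc1cccc(C2CC(=O)c3c(OCc4ccccc4)c(OC)c(OCc4ccccc4)c(OC)c3O2)c1OC | intermediate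
9 | 5,7-bis(benzyloxy)-2-(2,3-dimethoxyphenyl)-6,8-dimethoxy-4H-chromen-4-one | COc1cccc(-c2cc(=O)c3c(OCc4ccccc4)c(OC)c(OCc4ccccc4)c(OC)c3o2)c1OC | intermediate
10 | 5,7-dihydroxy-2-(2,3-dimethoxyphenyl)-6,8-dimethoxy-4H-chromen-4-one (achiral) | COc1cccc(-c2cc(=O)c3c(O)c(OC)c(O)c(OC)c3o2)c1OC | target

**Totals**
Total step count: 6. Longest linear sequence: 6 steps (1 to 10); aldehyde 5 is bought.

**Three steps most likely to fail**

Step 3 (double methanolysis). The C5 bromide sits between two benzyloxy groups, so hydrodebromination or a stalled second substitution is the main danger. The fallback sets out from 2 and comes back at 10; it oxygenates ring A last, on the free 5,7-diphenol, where each C–Br is flanked by phenoxides. Condensation of 2 with 5 (KOH, EtOH, rt) gives, through the aldol adduct 1-[4,6-bis(benzyloxy)-2-hydroxyphenyl]-3-(2,3-dimethoxyphenyl)-3-hydroxypropan-1-one F1, the chalcone (E)-1-[4,6-bis(benzyloxy)-2-hydroxyphenyl]-3-(2,3-dimethoxyphenyl)prop-2-en-1-one F2. I2/DMSO at 120 °C closes ring C through the flavanone 5,7-bis(benzyloxy)-2-(2,3-dimethoxyphenyl)chroman-4-one F3 to 5,7-bis(benzyloxy)-2-(2,3-dimethoxyphenyl)-4H-chromen-4-one F4. Hydrogenolysis (H2, 10% Pd/C) gives 5,7-dihydroxy-2-(2,3-dimethoxyphenyl)-4H-chromen-4-one F5. NBS (2.05 equiv, DMF, 0 °C) brominates C6 and C8 to 6,8-dibromo-5,7-dihydroxy-2-(2,3-dimethoxyphenyl)-4H-chromen-4-one F6. NaOMe/CuBr in DMF–MeOH at reflux then gives 10 directly.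

Step 5 (oxidative cyclisation). The chalcone is doubly ortho-substituted; the reaction may stall at flavanone 8, and HI may strip the 5-O-benzyl group (such material still converges on 10 in step 6). The fallback sets out from 4 and comes back at 9; it replaces the chalcone oxidation by a Claisen-type C-acylation and cyclodehydration, with no oxidant. Treating 4 with LiN(SiMe3)2 (3.3 equiv, THF, −78 °C) and then 2,3-dimethoxybenzoyl chloride (COc1cccc(C(Cl)=O)c1OC) gives the β-diketone 1-[4,6-bis(benzyloxy)-2-hydroxy-3,5-dimethoxyphenyl]-3-(2,3-dimethoxyphenyl)propane-1,3-dione F7. NaOAc in AcOH at 100 °C closes it to the hemiketal 5,7-bis(benzyloxy)-2-(2,3-dimethoxyphenyl)-2-hydroxy-6,8-dimethoxychroman-4-one F8, which loses water to 9.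

Step 1 (selective bis-O-benzylation). Mixtures of mono-, di- and tri-O-benzyl ethers and some C-benzylation can lower the yield. The fallback sets out from 1 and comes back at 2; it over-protects and then unmasks one position. Exhaustive benzylation of 1 (BnBr 3.5 equiv, K2CO3, DMF, 60 °C) gives 2,4,6-tris(benzyloxy)acetophenone F9. BCl3 (1.05 equiv, CH2Cl2, −78 °C) then removes a single benzyl group ortho to the carbonyl through the boron chelate and returns 2.

**Further compounds**
F1 | step 3 | racemic 1-[4,6-bis(benzyloxy)-2-hydroxyphenyl]-3-(2,3-dimethoxyphenyl)-3-hydroxypropan-1-one | COc1cccc(C(O)CC(=O)c2c(O)cc(OCc3ccccc3)cc2OCc2ccccc2)c1OC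
F2 | step 3 | (E)-1-[4,6-bis(benzyloxy)-2-hydroxyphenyl]-3-(2,3-dimethoxyphenyl)prop-2-en-1-one | COc1cccc(/C=C/C(=O)c2c(O)cc(OCc3ccccc3)cc2OCc2ccccc2)c1OC
F3 | step 3 | racemic 5,7-bis(benzyloxy)-2-(2,3-dimethoxyphenyl)chroman-4-one | COc1cccc(C2CC(=O)c3c(OCc4ccccc4)cc(OCc4ccccc4)cc3O2)c1OC
F4 | step 3 | 5,7-bis(benzyloxy)-2-(2,3-dimethoxyphenyl)-4H-chromen-4-one | COc1cccc(-c2cc(=O)c3c(OCc4ccccc4)cc(OCc4ccccc4)cc3o2)c1OC
F5 | step 3 | 5,7-dihydroxy-2-(2,3-dimethoxyphenyl)-4H-chromen-4-one | COc1cccc(-c2cc(=O)c3c(O)cc(O)cc3o2)c1OC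
F6 | step 3 | 6,8-dibromo-5,7-dihydroxy-2-(2,3-dimethoxyphenyl)-4H-chromen-4-one | COc1cccc(-c2cc(=O)c3c(O)c(Br)c(O)c(Br)c3o2)c1OC
F7 | step 5 | 1-[4,6-bis(benzyloxy)-2-hydroxy-3,5-dimethoxyphenyl]-3-(2,3-dimethoxyphenyl)propane-1,3-dione | COc1cccc(C(=O)CC(=O)c2c(O)c(OC)c(OCc3ccccc3)c(OC)c2OCc2ccccc2)c1OC
F8 | step 5 | racemic 5,7-bis(benzyloxy)-2-(2,3-dimethoxyphenyl)-2-hydroxy-6,8-dimethoxychroman-4-one | COc1cccc(C2(O)CC(=O)c3c(OCc4ccccc4)c(OC)c(OCc4ccccc4)c(OC)c3O2)c1OC
F9 | step 1 | 2,4,6-tris(benzyloxy)acetophenone | CC(=O)c1c(OCc2ccccc2)cc(OCc2ccccc2)cc1OCc1ccccc1
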